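**Retrosynthetic overview** (ring atoms: C1 lactone carbonyl, C2 CHMe, C3 ketone, C4 C(OH)(CH2OH), C5 CH2, C6=C7, C8 CHMe, C9 CH2, C10 methylidene carbon, C11=C12, C13 CH(Et)–O)
- The strategy rests on the ring-cis trisubstituted alkene C6=C7 (CH3 on C6, H on C7) of the 14-membered lactone: it is a ring alkyne C6≡C7 plus syn-delivered H and CH3. Target ⇐ desilylation, C6–I → C6–CH3, C6–Sn → C6–I, syn-hydrostannation ⇐ cycloalkyne 33.
- 33 ⇐ ring-closing alkyne metathesis of the bis(methyl-capped) seco diyne 32; this is the only ring and it is formed once.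
- 32 ⇐ aldol/oxidation (C2–C3) between propanoate 29 and aldehyde 9 (C3–C6; C4 from Sharpless epoxidation of mono-silylated 2-methylenepropane-1,3-diol, then propynyl opening).
- 29 ⇐ Negishi coupling (C10–C11) of bromide 18 (C7–C10; C8 by Evans alkylation with 2,3-dibromopropene) with iodide 26 (C11–C13; from (S)-pent-1-yn-3-ol by anti-carbomagnesiation/iodination).

Key step: step 20

Assumption: C2 lies between the lactone and ketone carbonyls and epimerises through the enol, so 32–36 are expected as C2-epimer mixtures (the 2R epimer is drawn), and the 2R configuration of the target is taken to be the thermodynamically preferred one in the free macrolactone.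

**Fragment A: aldehyde 9 (C3–C6)**

Step 1
Reactants: 1 2-methylenepropane-1,3-diol
Product: 3 2-{[(tert-butyldimethylsilyl)oxy]methyl}prop-2-en-1-ol, via monosodium alkoxide 2 (not isolated)
Conditions: NaH (1.0 equiv), THF, 0 °C to rt; TBSCl (1.0 equiv), rt
Reagents that add atoms: tert-butyldimethylsilyl chloride, CC(C)(C)[Si](C)(C)Cl
Why: Monosilylation of a symmetrical diol through its sparingly soluble monosodium alkoxide, which is silylated faster than it can equilibrate to the dialkoxide (O-silylation of an alkoxide).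

Step 2
Reactants: 3 2-{[(tert-butyldimethylsilyl)oxy]methyl}prop-2-en-1-ol
Product: 4 [(2S)-2-{[(tert-butyldimethylsilyl)oxy]methyl}oxiran-2-yl]methanol
Conditions: Ti(OiPr)4 (10 mol%), L-(+)-diethyl tartrate (12 mol%), t-BuOOH (2 equiv, decane), 4 Å MS, CH2Cl2, −20 °C
Reagents that add atoms: tert-butyl hydroperoxide, CC(C)(C)OO
Why: Sharpless asymmetric epoxidation of a 2-substituted allylic alcohol, in which the titanium/L-(+)-tartrate complex delivers oxygen to the alkene face that fixes the quaternary carbon (future C4) in the sense needed for 4S in the target, the same facial rule that converts 2-methylallyl alcohol into (S)-2-methylglycidol.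

Step 3
Reactants: 4 [(2S)-2-{[(tert-butyldimethylsilyl)oxy]methyl}oxiran-2-yl]methanol
Product: 5 (2R)-2-{[(tert-butyldimethylsilyl)oxy]methyl}-2-{[(triethylsilyl)oxy]methyl}oxirane
Conditions: TESCl, imidazole, CH2Cl2, 0 °C
Reagents that add atoms: chlorotriethylsilane, CC[Si](Cl)(CC)CC
Why: Silylation under non-alkoxide conditions caps the free hydroxymethyl arm before any strong base is used, so that no silyl migration between the two CH2O arms (which would racemise the quaternary centre) can occur in the next step.

Step 4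
Reactants: 5 (2R)-2-{[(tert-butyldimethylsilyl)oxy]methyl}-2-{[(triethylsilyl)oxy]methyl}oxirane
Product: 6 (2R)-1-[(tert-butyldimethylsilyl)oxy]-2-{[(triethylsilyl)oxy]methyl}hex-4-yn-2-ol
Conditions: MeC≡CLi (2 equiv), BF3·OEt2 (2 equiv), THF, −78 °C
Reagents that add atoms: propynyllithium, [Li]C#CC
Why: BF3-assisted SN2 opening of the 2,2-disubstituted epoxide by the alkynyllithium takes place at the unsubstituted CH2 terminus, so the C–O bond of the quaternary centre is not broken and its configuration is retained.

Step 5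
Reactants: 6 (2R)-1-[(tert-butyldimethylsilyl)oxy]-2-{[(triethylsilyl)oxy]methyl}hex-4-yn-2-ol
Product: 7 (2R)-1-[(tert-butyldimethylsilyl)oxy]-2-[(triethylsilyl)oxy]-2-{[(triethylsilyl)oxy]methyl}hex-4-yne
Conditions: TESOTf, 2,6-lutidine, CH2Cl2, −78 to 0 °C
Reagents that add atoms: triethylsilyl trifluoromethanesulfonate, CC[Si](CC)(CC)OS(=O)(=O)C(F)(F)F
Why: Silyl triflate with a hindered pyridine base is the standard silylation of a hindered tertiary alcohol.

Step 6
Reactants: 7 (2R)-1-[(tert-butyldimethylsilyl)oxy]-2-[(triethylsilyl)oxy]-2-{[(triethylsilyl)oxy]methyl}hex-4-yne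
Product: 9 (2S)-2-{[(tert-butyldimethylsilyl)oxy]methyl}-2-[(triethylsilyl)oxy]hex-4-ynal, via primary alcohol 8 (not isolated)
Conditions: (COCl)2 (5 equiv), DMSO (10 equiv), CH2Cl2, −78 to −30 °C; Et3N, −78 to 0 °C
Reagents that add atoms: none
Why: Swern oxidation run directly on the silyl ether, in which the activated DMSO/chloride medium cleaves only the primary triethylsilyl ether (the tertiary TES and the TBS ether are too hindered or too robust) and the freed alcohol is oxidised in the same flask to an aldehyde that has no α-hydrogen and cannot epimerise.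

**Fragment B: bromide 18 (C7–C10)**

Step 7
Reactants: 10 (4R)-4-benzyl-3-propanoyl-1,3-oxazolidin-2-one; 11 2,3-dibromoprop-1-ene
Product: 13 (4R)-4-benzyl-3-[(2S)-4-bromo-2-methylpent-4-enoyl]-1,3-oxazolidin-2-one, via sodium Z-enolate 12 (not isolated)
Conditions: NaN(SiMe3)2 (1.1 equiv), THF, −78 °C; 11 (3 equiv), −78 to −45 °C
Reagents that add atoms: none
Why: Evans alkylation, in which the chelated sodium Z-enolate is attacked by the allylic bromide on the face opposite the benzyl group of the (R)-auxiliary, setting the future C8 methyl stereocentre as S while the vinylic bromide stays inert as the later coupling handle.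

Step 8
Reactants: 13 (4R)-4-benzyl-3-[(2S)-4-bromo-2-methylpent-4-enoyl]-1,3-oxazolidin-2-one
Product: 14 (2S)-4-bromo-2-methylpent-4-en-1-ol
Conditions: LiBH4, MeOH (1.5 equiv), Et2O, 0 °C
Reagents that add atoms: none
Why: Reductive cleavage of the N-acyl oxazolidinone by borohydride at the exocyclic carbonyl releases the primary alcohol without touching the stereocentre or the vinyl bromide.

Step 9
Reactants: 14 (2S)-4-bromo-2-methylpent-4-en-1-ol
Product: 15 (2S)-4-bromo-2-methylpent-4-enal
Conditions: Dess–Martin periodinane, NaHCO3, CH2Cl2, 0 °C to rt; used crude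
Reagents that add atoms: none
Why: Dess–Martin oxidation under buffered, non-basic conditions gives the α-methyl aldehyde without epimerisation.

Step 10
Reactants: 15 (2S)-4-bromo-2-methylpent-4-enal
Product: 16 (4S)-2-bromo-4-methylhex-1-en-5-yne
Conditions: dimethyl (1-diazo-2-oxopropyl)phosphonate, K2CO3, MeOH, 0 °C to rt
Reagents that add atoms: dimethyl (1-diazo-2-oxopropyl)phosphonate, COP(=O)(OC)C(=[N+]=[N-])C(C)=O
Why: Ohira–Bestmann (Seyferth–Gilbert-type) homologation, in which the diazomethylphosphonate anion adds to the aldehyde and the derived alkylidene carbene rearranges by 1,2-hydride shift to the terminal alkyne under conditions mild enough for the α-stereocentre to survive.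

Step 11
Reactants: 16 (4S)-2-bromo-4-methylhex-1-en-5-yne
Product: 18 (4S)-2-bromo-4-methylhept-1-en-5-yne, via lithium acetylide 17 (not isolated)
Conditions: LiN(SiMe3)2 (1.1 equiv), THF, −78 °C; MeI, DMPU, −78 °C to rt
Reagents that add atoms: iodomethane, CI
Why: Deprotonation of the terminal alkyne by an amide base that cannot undergo bromine–lithium exchange, followed by SN2 methylation of the acetylide, installs the methyl cap needed for alkyne metathesis.

**Fragment C: iodide 26 (C11–C13)**

Step 12
Reactants: 19 propanoyl chloride; 20 bis(trimethylsilyl)acetylene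
Product: 21 1-(trimethylsilyl)pent-1-yn-3-one
Conditions: AlCl3 (1.1 equiv), CH2Cl2, 0 °C
Reagents that add atoms: none
Why: Friedel–Crafts-type ipso-acylation of the silylalkyne, in which the acylium ion attacks the silicon-bearing alkyne carbon and loss of Me3SiCl gives the ynone, which is deactivated toward a second acylation.

Step 13
Reactants: 21 1-(trimethylsilyl)pent-1-yn-3-one
Product: 22 (3S)-1-(trimethylsilyl)pent-1-yn-3-ol
Conditions: RuCl(p-cymene)[(S,S)-TsDPEN] (1 mol%), i-PrOH, rt
Reagents that add atoms: none
Why: Noyori asymmetric transfer hydrogenation of an alkynyl ketone, in which the (S,S)-catalyst delivers hydride to the carbonyl face that gives the (S)-propargylic alcohol (future C13), the alkynyl group taking the place an aryl group occupies next to the arene ligand.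

Step 14
Reactants: 22 (3S)-1-(trimethylsilyl)pent-1-yn-3-ol
Product: 23 (3S)-pent-1-yn-3-ol
Conditions: K2CO3 (cat.), MeOH, rt; volatile product carried on as an ethereal solution
Reagents that add atoms: none
Why: Carbonate-catalysed methanolysis of the alkynyl C–Si bond leaves the carbinol stereocentre untouched.

Step 15
Reactants: 23 (3S)-pent-1-yn-3-ol
Product: 25 (1Z,3S)-1-iodo-2-methylpent-1-en-3-ol, via alkenylmagnesium chelate 24 (not isolated)
Conditions: MeMgBr (3 equiv), CuI (15 mol%), Et2O, −10 °C to rt; I2 (1.5 equiv), THF, −20 °C to rt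
Reagents that add atoms: methylmagnesium bromide, C[Mg]Br; iodine, II
Why: Copper-catalysed anti-carbomagnesiation of a propargylic alkoxide puts methyl on the internal alkyne carbon and magnesium on the terminal one, trans to methyl and held in a five-membered chelate by the alkoxide, so that iodinolysis with retention gives the Z-iodide with iodine cis to the carbinol carbon.

Step 16
Reactants: 25 (1Z,3S)-1-iodo-2-methylpent-1-en-3-ol; 19 propanoyl chloride
Product: 26 (1Z,3S)-1-iodo-2-methylpent-1-en-3-yl propanoate
Conditions: pyridine, DMAP (cat.), CH2Cl2, 0 °C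
Reagents that add atoms: none
Why: Acylation of the secondary allylic alcohol under nucleophilic catalysis does not break the C–O bond, so the carbinol configuration is retained.

**Assembly and endgame**

Step 17
Reactants: 18 (4S)-2-bromo-4-methylhept-1-en-5-yne; 26 (1Z,3S)-1-iodo-2-methylpent-1-en-3-yl propanoate
Product: 29 (3S,4Z,8S)-4,8-dimethyl-6-methylideneundec-4-en-9-yn-3-yl propanoate, via alkenyllithium 27 (not isolated), via alkenylzinc chloride 28 (not isolated)
Conditions: 18 (1.3 equiv), t-BuLi (2.6 equiv), Et2O, −78 °C; ZnCl2 (THF), −78 to 0 °C; then 26, Pd(PPh3)4 (5 mol%), THF, rt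
Reagents that add atoms: none
Why: Negishi coupling, in which bromine–lithium exchange and transmetalation to zinc give an ester-tolerant alkenylzinc that couples with the Z-alkenyl iodide with retention at both sp2 carbons, forming the C10–C11 bond of the 2-substituted diene.

Step 18
Reactants: 29 (3S,4Z,8S)-4,8-dimethyl-6-methylideneundec-4-en-9-yn-3-yl propanoate; 9 (2S)-2-{[(tert-butyldimethylsilyl)oxy]methyl}-2-[(triethylsilyl)oxy]hex-4-ynal
Product: 31 (3S,4Z,8S)-4,8-dimethyl-6-methylideneundec-4-en-9-yn-3-yl (4S)-4-{[(tert-butyldimethylsilyl)oxy]methyl}-3-hydroxy-2-methyl-4-[(triethylsilyl)oxy]oct-6-ynoate (mixture of C2/C3 diastereomers), via lithium enolate 30 (not isolated)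
Conditions: LiN(iPr)2 (1.1 equiv), THF, −78 °C; 9, −78 °C; AcOH quench at −78 °C
Reagents that add atoms: none
Why: Aldol addition of the ester lithium enolate to a non-enolisable aldehyde forms C2–C3; the new C2/C3 configurations do not matter because C3 is oxidised next and C2 equilibrates, and the cold quench forestalls Ireland–Claisen rearrangement of the allylic ester enolate and silyl migration in the aldolate.

Step 19
Reactants: 31 aldol adduct (C2/C3 mixture)
Product: 32 seco diyne β-keto ester, (3S,4Z,8S)-4,8-dimethyl-6-methylideneundec-4-en-9-yn-3-yl (2R,4S)-4-{[(tert-butyldimethylsilyl)oxy]methyl}-2-methyl-3-oxo-4-[(triethylsilyl)oxy]oct-6-ynoate (2R drawn; C2 epimers interconvert)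
Conditions: Dess–Martin periodinane, NaHCO3, CH2Cl2, rt
Reagents that add atoms: none
Why: Dess–Martin oxidation converts the hindered C3 carbinol into the ketone under buffered conditions, collapsing the aldol diastereomers to one β-keto ester whose C2 centre is free to equilibrate.

Step 20
Reactants: 32 seco diyne β-keto ester
Product: 33 cycloalkyne lactone: 14-membered ring (ring O, C1–C13) with C6≡C7, C10=CH2, (11Z)-C11=C12(CH3), 13-ethyl, 8-methyl, 2-methyl-3-oxo, 4-OTES, 4-CH2OTBS; (2R,4S,8S,13S)
Conditions: Mo(≡CC6H4OMe-4)(OSiPh3)3 (15 mol%), powdered 5 Å MS, toluene (0.002 M), rt to 60 °C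
Reagents that add atoms: none
Why: The molybdenum alkylidyne engages each methyl-capped alkyne of 32 by [2+2] cycloaddition and cycloreversion through metallacyclobutadienes, so that C6 and C7 become triply bonded while but-2-yne is expelled and trapped by the 5 Å sieves, which makes the closure irreversible; the closest known reaction type is ring-closing alkyne metathesis of diynes to macrocyclic cycloalkynes with molybdenum alkylidyne silanolate catalysts. The single ring formed is the 14-membered lactone, closed end-to-end by the C6–C7 bond under high dilution, a ring size that accommodates the linear C5–C6≡C7–C8 unit without undue strain. No stereocentre is created: C4, C8 and C13 are untouched and C2 remains an equilibrating centre. The step needs alkyne-over-alkene chemoselectivity in the presence of the C10 methylidene/C11=C12 diene, which is intrinsic to alkylidyne catalysts because they do not engage C=C bonds, and it needs tolerance of the ketone, the ester and the silyl ethers, which the silanolate ligand sphere should provide. The α-branch at C8 and the quaternary C4 slow alkyne binding but should not prevent it, and the geometry of the future C6=C7 alkene is deliberately left open here, to be written in afterwards by a syn addition that on a ring alkyne can only give the ring-cis alkene.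

Step 21
Reactants: 33 cycloalkyne lactone
Product: 34 C6-tributylstannyl (6E, ring-cis) alkene: as 33 but with C6(SnBu3)=C7H, tin and the new hydrogen on the same side
Conditions: Pd(PPh3)4 (5 mol%), Bu3SnH (1.2 equiv, slow addition), THF, 0 °C
Reagents that add atoms: tributyltin hydride, CCCC[SnH](CCCC)CCCC
Why: Palladium-catalysed hydrostannation is a strict syn addition of H and Sn (hydropalladation, then C–Sn reductive elimination), which on the ring alkyne must give the ring-cis alkene, and tin is expected on C6 because C7 carries the α-branched C8 whereas C6 has only a methylene neighbour.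

Step 22
Reactants: 34 C6-stannane
Product: 35 C6-iodo (6E, ring-cis) alkene: as 34 with iodine in place of tin
Conditions: I2 (1.1 equiv), CH2Cl2, −40 to 0 °C
Reagents that add atoms: iodine, II
Why: Iododestannylation is an electrophilic ipso-substitution of the alkenyl C–Sn bond that is much faster than iodine addition to the diene and proceeds with retention of alkene geometry.

Step 23
Reactants: 35 C6-iodide
Product: 36 bis-silyl ether of the target: (6Z)-C6(CH3)=C7H, 4-OTES, 4-CH2OTBS
Conditions: MeZnCl (3 equiv), Pd(PPh3)4 (10 mol%), THF, 0 °C to rt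
Reagents that add atoms: methylzinc chloride, C[Zn]Cl
Why: Negishi methylation, in which oxidative addition of zerovalent palladium into the C6–I bond, transmetalation from MeZnCl and reductive elimination all proceed with retention, so methyl replaces iodine on C6 to give the ring-cis (6Z) trisubstituted alkene while the organozinc adds to neither ketone nor ester.

Step 24
Reactants: 36 bis-silyl ether
Product: 37 target, (2R,4S,8S,13S,6Z,11Z) macrolactone
Conditions: HF·pyridine, pyridine, THF, 0 °C to rt; silica gel chromatography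
Reagents that add atoms: none
Why: Fluoride cleavage of both Si–O bonds under acidic, buffered conditions forms no alkoxide, so the freed C4 hydroxyl cannot lactonise onto C1, and the pyridine buffer and chromatography let C2 settle into the preferred 2R configuration through the enol.

**Compound list**
1 | 2-methylenepropane-1,3-diol | C=C(CO)CO | starting material
2 | sodium 2-(hydroxymethyl)prop-2-en-1-olate | C=C(CO)C[O-].[Na+] | intermediate
3 | 2-{[(tert-butyldimethylsilyl)oxy]methyl}prop-2-en-1-ol | C=C(CO)CO[Si](C)(C)C(C)(C)C | intermediate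
4 | [(2S)-2-{[(tert-butyldimethylsilyl)oxy]methyl}oxiran-2-yl]methanol | OC[C@@]1(CO[Si](C)(C)C(C)(C)C)CO1 | intermediate
5 | (2R)-2-{[(tert-butyldimethylsilyl)oxy]methyl}-2-{[(triethylsilyl)oxy]methyl}oxirane | CC[Si](CC)(CC)OC[C@@]1(CO[Si](C)(C)C(C)(C)C)CO1 | intermediate
6 | (2R)-1-[(tert-butyldimethylsilyl)oxy]-2-{[(triethylsilyl)oxy]methyl}hex-4-yn-2-ol | CC[Si](CC)(CC)OC[C@@](O)(CO[Si](C)(C)C(C)(C)C)CC#CC | intermediate
7 | (2R)-1-[(tert-butyldimethylsilyl)oxy]-2-[(triethylsilyl)oxy]-2-{[(triethylsilyl)oxy]methyl}hex-4-yne | CC[Si](CC)(CC)OC[C@@](O[Si](CC)(CC)CC)(CO[Si](C)(C)C(C)(C)C)CC#CC | intermediate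
8 | (2R)-2-{[(tert-butyldimethylsilyl)oxy]methyl}-2-[(triethylsilyl)oxy]hex-4-yn-1-ol | OC[C@@](O[Si](CC)(CC)CC)(CO[Si](C)(C)C(C)(C)C)CC#CC | intermediate
9 | (2S)-2-{[(tert-butyldimethylsilyl)oxy]methyl}-2-[(triethylsilyl)oxy]hex-4-ynal | O=C[C@@](O[Si](CC)(CC)CC)(CO[Si](C)(C)C(C)(C)C)CC#CC | intermediate
10 | (4R)-4-benzyl-3-propanoyl-1,3-oxazolidin-2-one | CCC(=O)N1[C@H](Cc2ccccc2)COC1=O | starting material
11 | 2,3-dibromoprop-1-ene | C=C(Br)CBr | starting material
12 | sodium Z-enolate of 10 | C/C=C(\[O-])N1[C@H](Cc2ccccc2)COC1=O.[Na+] | intermediate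
13 | (4R)-4-benzyl-3-[(2S)-4-bromo-2-methylpent-4-enoyl]-1,3-oxazolidin-2-one | C=C(Br)C[C@H](C)C(=O)N1[C@H](Cc2ccccc2)COC1=O | intermediate
14 | (2S)-4-bromo-2-methylpent-4-en-1-ol | C=C(Br)C[C@H](C)CO | intermediate
15 | (2S)-4-bromo-2-methylpent-4-enal | C=C(Br)C[C@H](C)C=O | intermediate
16 | (4S)-2-bromo-4-methylhex-1-en-5-yne | C=C(Br)C[C@H](C)C#C | intermediate
17 | lithium acetylide of 16 | C=C(Br)C[C@H](C)C#C[Li] | intermediate
18 | (4S)-2-bromo-4-methylhept-1-en-5-yne | C=C(Br)C[C@H](C)C#CC | intermediate
19 | propanoyl chloride | CCC(=O)Cl | starting material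
20 | bis(trimethylsilyl)acetylene | C[Si](C)(C)C#C[Si](C)(C)C | starting material
21 | 1-(trimethylsilyl)pent-1-yn-3-one | CCC(=O)C#C[Si](C)(C)C | intermediate
22 | (3S)-1-(trimethylsilyl)pent-1-yn-3-ol | CC[C@H](O)C#C[Si](C)(C)C | intermediate
23 | (3S)-pent-1-yn-3-ol | CC[C@H](O)C#C | intermediate
24 | (5S)-5-ethyl-4-methyl-2,5-dihydro-1,2-oxamagnesole (cyclic alkenylmagnesium alkoxide) | CC[C@@H]1O[Mg]C=C1C | intermediate
25 | (1Z,3S)-1-iodo-2-methylpent-1-en-3-ol | I/C=C(/C)[C@H](CC)O | intermediate
26 | (1Z,3S)-1-iodo-2-methylpent-1-en-3-yl propanoate | I/C=C(/C)[C@H](CC)OC(=O)CC | intermediate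
27 | [(4S)-4-methylhept-1-en-5-yn-2-yl]lithium | C=C([Li])C[C@H](C)C#CC | intermediate
28 | chloro[(4S)-4-methylhept-1-en-5-yn-2-yl]zinc | C=C([Zn]Cl)C[C@H](C)C#CC | intermediate
29 | (3S,4Z,8S)-4,8-dimethyl-6-methylideneundec-4-en-9-yn-3-yl propanoate | CC#C[C@@H](C)CC(=C)/C=C(/C)[C@H](CC)OC(=O)CC | intermediate
30 | lithium enolate of 29 | CC#C[C@@H](C)CC(=C)/C=C(/C)[C@H](CC)O/C(O[Li])=C\C | intermediate
31 | aldol adduct, C3 carbinol (C2/C3 mixture) | CC#C[C@@H](C)CC(=C)/C=C(/C)[C@H](CC)OC(=O)C(C)C(O)[C@@](O[Si](CC)(CC)CC)(CO[Si](C)(C)C(C)(C)C)CC#CC | intermediate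
32 | seco diyne β-keto ester (2R drawn) | CC#C[C@@H](C)CC(=C)/C=C(/C)[C@H](CC)OC(=O)[C@H](C)C(=O)[C@@](O[Si](CC)(CC)CC)(CO[Si](C)(C)C(C)(C)C)CC#CC | intermediate
33 | 14-membered cycloalkyne lactone, C6≡C7, bis-silyl protected | C=C1/C=C(/C)[C@H](CC)OC(=O)[C@H](C)C(=O)[C@@](O[Si](CC)(CC)CC)(CO[Si](C)(C)C(C)(C)C)CC#C[C@@H](C)C1 | intermediate
34 | C6-tributylstannyl ring-cis alkene | C=C1/C=C(/C)[C@H](CC)OC(=O)[C@H](C)C(=O)[C@@](O[Si](CC)(CC)CC)(CO[Si](C)(C)C(C)(C)C)C/C([Sn](CCCC)(CCCC)CCCC)=C\[C@@H](C)C1 | intermediate
35 | C6-iodo ring-cis alkene | C=C1/C=C(/C)[C@H](CC)OC(=O)[C@H](C)C(=O)[C@@](O[Si](CC)(CC)CC)(CO[Si](C)(C)C(C)(C)C)C/C(I)=C\[C@@H](C)C1 | intermediate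
36 | bis-silyl ether of the target (4-OTES, 4-CH2OTBS) | C=C1/C=C(/C)[C@H](CC)OC(=O)[C@H](C)C(=O)[C@@](O[Si](CC)(CC)CC)(CO[Si](C)(C)C(C)(C)C)C/C(C)=C\[C@@H](C)C1 | intermediate
37 | CNP0240796.3, (2R,4S,8S,13S,6Z,11Z) macrolactone | C=C1/C=C(/C)[C@H](CC)OC(=O)[C@H](C)C(=O)[C@@](O)(CO)C/C(C)=C\[C@@H](C)C1 | target

**Step count and risks**

Total step count: 24. Longest linear sequence: 13 steps (steps 7–11, then 17–24; the other two branches are equally long).

Steps most likely to fail:

1. Step 20 (ring-closing alkyne metathesis). The enolisable 2-methyl-3-oxo ester may protonate or chelate the alkylidyne and stop turnover, or intermolecular metathesis may outrun ring closure and give oligomers. Fallback, from 31 back to 33: the ring is closed before the ketone exists. The C3 hydroxyl of 31 is silylated (TMSCl, imidazole, CH2Cl2, 0 °C) to the C3 trimethylsilyl ether of the seco diyne F1. The same alkylidyne with 5 Å sieves closes this non-acidic ester to the C3-silyloxy cycloalkyne F2. Only the secondary trimethylsilyl ether is then cleaved (PPTS, MeOH, 0 °C) to the C3-hydroxy cycloalkyne F3, and Dess–Martin oxidation of F3 gives 33.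

2. Step 21 (hydrostannation). Regiocontrol in the hydropalladation may be poor, with tin delivered to C7 as well as C6, and palladium hydride may reductively open the allylic lactone. Fallback, from 33 to 37: the hydride donor is tethered to the C4 oxygen so that only C6 is within reach in an exo mode.
   - HF·pyridine/pyridine removes both silyl groups from 33 to give the cycloalkyne diol F4.
   - Chlorodimethylsilane/imidazole converts both hydroxyls into dimethylsilyl ethers, the bis(hydrosilyl) ether F5.
   - Pt2[(CH2=CHSiMe2)2O]3 (zerovalent platinum, THF, rt) induces intramolecular syn-hydrosilylation, 5-exo-dig from the C4–O–Si–H unit, to the spiro-1,2-oxasilolane with silicon on C6 and hydrogen on C7, the cyclic alkenylsiloxane F6.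
   - Iododesilylation with N-iodosuccinimide in hexafluoroisopropanol at 0 °C, with a KHF2 work-up that strips the remaining Si–O bonds, gives with retention the C6-iodo diol F7.
   - Stille methylation of F7 with SnMe4 (Pd(PPh3)4, CuI, DMF, 45 °C), chosen because it forms no alkoxide next to the β-keto lactone, gives 37.

3. Step 23 (methylation of the iodide). The organozinc may deprotonate the β-keto ester, and zerovalent palladium may ionise the allylic β-keto lactone (Tsuji–Trost-type decarboxylative ring opening) faster than the hindered C6 iodide couples. Fallback, from 34 to 36: the polarity is reversed and the iodide is skipped. Stannane 34 is methylated directly with MeI under Pd(PPh3)4, copper thiophene-2-carboxylate Cu(O2CC4H3S) (monovalent copper) and [NBu4][Ph2PO2] in DMF at rt, a base-free Stille-type methylation with retention of alkene geometry. No new compound arises on this path (F0).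

**Further compounds**
F1 | step 20 | C3 trimethylsilyl ether of the seco diyne (C2/C3 mixture) | CC#C[C@@H](C)CC(=C)/C=C(/C)[C@H](CC)OC(=O)C(C)C(O[Si](C)(C)C)[C@@](O[Si](CC)(CC)CC)(CO[Si](C)(C)C(C)(C)C)CC#CC
F2 | step 20 | C3-silyloxy cycloalkyne | C=C1/C=C(/C)[C@H](CC)OC(=O)C(C)C(O[Si](C)(C)C)[C@@](O[Si](CC)(CC)CC)(CO[Si](C)(C)C(C)(C)C)CC#C[C@@H](C)C1
F3 | step 20 | C3-hydroxy cycloalkyne | C=C1/C=C(/C)[C@H](CC)OC(=O)C(C)C(O)[C@@](O[Si](CC)(CC)CC)(CO[Si](C)(C)C(C)(C)C)CC#C[C@@H](C)C1
F4 | step 21 | cycloalkyne diol | C=C1/C=C(/C)[C@H](CC)OC(=O)[C@H](C)C(=O)[C@@](O)(CO)CC#C[C@@H](C)C1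
F5 | step 21 | bis(hydrosilyl) ether | C=C1/C=C(/C)[C@H](CC)OC(=O)[C@H](C)C(=O)[C@@](O[SiH](C)C)(CO[SiH](C)C)CC#C[C@@H](C)C1
F6 | step 21 | cyclic alkenylsiloxane (spiro-1,2-oxasilolane, Si on C6) | C=C1/C=C(/C)[C@H](CC)OC(=O)[C@H](C)C(=O)[C@]2(CO[SiH](C)C)O[Si](C)(C)/C(C2)=C/[C@@H](C)C1
F7 | step 21 | C6-iodo diol | C=C1/C=C(/C)[C@H](CC)OC(=O)[C@H](C)C(=O)[C@@](O)(CO)C/C(I)=C\[C@@H](C)C1
F0 | step 23 | none | none
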